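The route rests on the bond from ring-B carbon C1′ to C2 of the pyranone ring C. C2 is the β-carbon of the C4 ketone; at the chromone oxidation level O1–C2=C3–C4=O is a flat vinylogous ester, so C2 accepts an aryl nucleophile and the C2 stereocentre does not yet exist. A rhodium-catalysed asymmetric 1,4-addition joins the complete erythro arylglycerol β-aryl ether, as its arylboronic acid, to 5,7-bis(benzyloxy)chromone and sets (2S) under ligand control in the same operation. The boronic acid comes from an Evans syn glycolate aldol (threo), Mitsunobu inversion of the benzylic carbinol (erythro) and borylation of the aryl bromide.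

Key step: step 10

Assumption: (S)-MeO-F12-BIPHEP, i.e. (S)-(6,6′-dimethoxybiphenyl-2,2′-diyl)bis[bis(3,4,5-trifluorophenyl)phosphine], is taken to deliver the aryl group to the chromone face that gives (2S), by analogy with (S)-BINAP and cyclohexenone; if the opposite face is delivered, the (R)-ligand is used with no other change.

Step 1
Reactants: 1 4-bromo-2,6-dimethoxyphenol
Product: 2 2-(4-bromo-2,6-dimethoxyphenoxy)acetic acid
Conditions: ClCH2CO2H, NaOH, H2O, reflux; then HCl
Reagents that add atoms: chloroacetic acid, OC(=O)CCl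
Why: Williamson ether synthesis, in which the phenoxide displaces chloride from chloroacetate by SN2 while the aryl bromide and the methyl ethers are inert.

Step 2
Reactants: 2 2-(4-bromo-2,6-dimethoxyphenoxy)acetic acid; 3 (R)-4-benzyloxazolidin-2-one
Product: 5 (R)-4-benzyl-3-[2-(4-bromo-2,6-dimethoxyphenoxy)acetyl]oxazolidin-2-one, via mixed pivalic anhydride 4 (not isolated)
Conditions: PivCl, Et3N, THF, −20 °C; then 3, LiCl, rt
Reagents that add atoms: none
Why: N-acylation of the oxazolidinone through a mixed anhydride, which is attacked at its less hindered aryloxyacetyl carbonyl under mild LiCl/Et3N activation.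

Step 3
Reactants: 5 (R)-4-benzyl-3-[2-(4-bromo-2,6-dimethoxyphenoxy)acetyl]oxazolidin-2-one; 6 4-(benzyloxy)-3-methoxybenzaldehyde
Product: 9 (R)-4-benzyl-3-[(2R,3S)-3-[4-(benzyloxy)-3-methoxyphenyl]-2-(4-bromo-2,6-dimethoxyphenoxy)-3-hydroxypropanoyl]oxazolidin-2-one, via (Z)-dibutylboron enolate 7 (not isolated), via dibutylboron aldolate 8 (not isolated)
Conditions: Bu2BOTf, i-Pr2NEt, CH2Cl2, −78 to 0 °C; then 6, −78 to 0 °C; pH 7 buffer, MeOH, H2O2
Reagents that add atoms: none
Why: Evans boron syn aldol reaction, in which the (Z)-enolate reacts through a Zimmerman–Traxler chair on the face away from the benzyl group of the dipole-opposed auxiliary, so the aryloxy-bearing carbon is set absolutely (2R here, S after reduction) and the carbinol comes out syn to it (3S, the threo series), to be corrected in step 6.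

Step 4
Reactants: 9 (R)-4-benzyl-3-[(2R,3S)-3-[4-(benzyloxy)-3-methoxyphenyl]-2-(4-bromo-2,6-dimethoxyphenoxy)-3-hydroxypropanoyl]oxazolidin-2-one
Product: 10 (1S,2S)-1-[4-(benzyloxy)-3-methoxyphenyl]-2-(4-bromo-2,6-dimethoxyphenoxy)propane-1,3-diol (threo)
Conditions: LiBH4, THF, H2O (1 equiv), 0 °C
Reagents that add atoms: none
Why: Reductive cleavage of the N-acyl oxazolidinone by hydride attack at the exocyclic carbonyl, which touches no stereocentre (the descriptor at C2 changes from R to S only because CH2OH ranks below the former imide carbon) and leaves the aryl bromide and the benzyl ether intact.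

Step 5
Reactants: 10 (1S,2S)-1-[4-(benzyloxy)-3-methoxyphenyl]-2-(4-bromo-2,6-dimethoxyphenoxy)propane-1,3-diol
Product: 11 (1S,2S)-1-[4-(benzyloxy)-3-methoxyphenyl]-2-(4-bromo-2,6-dimethoxyphenoxy)-3-[(tert-butyldimethylsilyl)oxy]propan-1-ol
Conditions: TBSCl, imidazole, CH2Cl2, 0 °C
Reagents that add atoms: tert-butyldimethylsilyl chloride, CC(C)(C)[Si](C)(C)Cl
Why: Selective silylation, since the primary hydroxyl reacts far faster with TBSCl than the hindered secondary benzylic one.

Step 6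
Reactants: 11 (1S,2S)-1-[4-(benzyloxy)-3-methoxyphenyl]-2-(4-bromo-2,6-dimethoxyphenoxy)-3-[(tert-butyldimethylsilyl)oxy]propan-1-ol
Product: 12 (1R,2S)-1-[4-(benzyloxy)-3-methoxyphenyl]-2-(4-bromo-2,6-dimethoxyphenoxy)-3-[(tert-butyldimethylsilyl)oxy]propyl 4-nitrobenzoate
Conditions: 4-O2NC6H4CO2H, PPh3, DIAD, THF, 0 °C to rt
Reagents that add atoms: 4-nitrobenzoic acid, OC(=O)c1ccc(cc1)[N+](=O)[O-]
Why: Mitsunobu reaction, in which the carboxylate displaces the alkoxyphosphonium group by SN2 and inverts the benzylic carbinol from 1S to 1R (threo to erythro), the acidic pronucleophile and low temperature favouring SN2 over ionisation.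

Step 7
Reactants: 12 (1R,2S)-1-[4-(benzyloxy)-3-methoxyphenyl]-2-(4-bromo-2,6-dimethoxyphenoxy)-3-[(tert-butyldimethylsilyl)oxy]propyl 4-nitrobenzoate
Product: 13 (1R,2S)-1-[4-(benzyloxy)-3-methoxyphenyl]-2-(4-bromo-2,6-dimethoxyphenoxy)-3-[(tert-butyldimethylsilyl)oxy]propan-1-ol (erythro)
Conditions: K2CO3 (cat.), MeOH/THF, 0 °C to rt
Reagents that add atoms: none
Why: Zemplén-type transesterification cleaves the activated ester at its acyl carbon, so the new 1R configuration is retained and the primary silyl ether, the benzyl ether and the aryl bromide survive.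

Step 8
Reactants: 13 (1R,2S)-1-[4-(benzyloxy)-3-methoxyphenyl]-2-(4-bromo-2,6-dimethoxyphenoxy)-3-[(tert-butyldimethylsilyl)oxy]propan-1-ol
Product: 14 [4-({(1R,2S)-1-[4-(benzyloxy)-3-methoxyphenyl]-3-[(tert-butyldimethylsilyl)oxy]-1-hydroxypropan-2-yl}oxy)-3,5-dimethoxyphenyl]boronic acid
Conditions: B2(OH)4, XPhos Pd G2 (cat.), XPhos, KOAc, EtOH, 80 °C
Reagents that add atoms: tetrahydroxydiboron, OB(O)B(O)O
Why: Miyaura-type palladium-catalysed borylation (oxidative addition into C–Br, acetate-assisted transmetalation from the diboron, reductive elimination) should give the boronic acid directly and tolerates the free hydroxyl.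

Step 9
Reactants: 15 5,7-dihydroxy-4H-chromen-4-one
Product: 16 5,7-bis(benzyloxy)-4H-chromen-4-one
Conditions: BnBr, K2CO3, DMF, 70 °C
Reagents that add atoms: benzyl bromide, BrCc1ccccc1
Why: Williamson O-benzylation of both phenols, with heating to overcome the hydrogen bond of the 5-hydroxyl to the C4 carbonyl.

Step 10
Reactants: 14 [4-({(1R,2S)-1-[4-(benzyloxy)-3-methoxyphenyl]-3-[(tert-butyldimethylsilyl)oxy]-1-hydroxypropan-2-yl}oxy)-3,5-dimethoxyphenyl]boronic acid; 16 5,7-bis(benzyloxy)-4H-chromen-4-one (1.5 equiv)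
Product: 17 (2S)-5,7-bis(benzyloxy)-2-[4-({(1R,2S)-1-[4-(benzyloxy)-3-methoxyphenyl]-3-[(tert-butyldimethylsilyl)oxy]-1-hydroxypropan-2-yl}oxy)-3,5-dimethoxyphenyl]chroman-4-one
Conditions: [Rh(OH)(cod)]2 (cat.), (S)-MeO-F12-BIPHEP, toluene/H2O, rt
Reagents that add atoms: none
Why: Transmetalation of 14 to the Rh(I)–OH complex gives an aryl–Rh(I) species, the chromone C2=C3 bond coordinates and inserts so that the aryl group goes to C2 and rhodium to C3 (oxa-π-allyl enolate), and water protonates the enolate and regenerates Rh–OH. The closest known reaction type is the Rh-catalysed asymmetric 1,4-addition of arylboronic acids to chromones with electron-poor atropisomeric diphosphines (Hayashi–Miyaura reaction). No ring is closed: ring C is already present in 16 and only its C2 changes from sp2 to sp3. The new C2 stereocentre is controlled by the ligand, which differentiates the two faces of the flat chromone in the insertion step, and the remote (1R,2S) centres of 14 are not expected to interfere. The step needs 1,4- over 1,2-addition, no second addition to the C4 ketone of 17 and no β-aryloxide elimination of the rhodium enolate to a chalcone (which would erase C2); base-free conditions at room temperature, fast protonation by water, the peri 5-benzyloxy group that screens C4 and the highly active electron-poor catalyst should secure these. The free benzylic hydroxyl, the silyl ether and the benzyl ethers are inert to Rh(I) and water.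

Step 11
Reactants: 17 (2S)-5,7-bis(benzyloxy)-2-[4-({(1R,2S)-1-[4-(benzyloxy)-3-methoxyphenyl]-3-[(tert-butyldimethylsilyl)oxy]-1-hydroxypropan-2-yl}oxy)-3,5-dimethoxyphenyl]chroman-4-one
Product: 18 (2S)-5,7-bis(benzyloxy)-2-[4-({(1R,2S)-1-[4-(benzyloxy)-3-methoxyphenyl]-1,3-dihydroxypropan-2-yl}oxy)-3,5-dimethoxyphenyl]chroman-4-one
Conditions: Et3N·3HF, THF, rt
Reagents that add atoms: none
Why: Fluoride-mediated desilylation with a nearly neutral reagent, which avoids both base-induced retro-oxa-Michael opening at C2 and acid-induced ionisation of the benzylic alcohol.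

Step 12
Reactants: 18 (2S)-5,7-bis(benzyloxy)-2-[4-({(1R,2S)-1-[4-(benzyloxy)-3-methoxyphenyl]-1,3-dihydroxypropan-2-yl}oxy)-3,5-dimethoxyphenyl]chroman-4-one
Product: 19 (2S)-5,7-dihydroxy-2-[4-({(1R,2S)-1,3-dihydroxy-1-(4-hydroxy-3-methoxyphenyl)propan-2-yl}oxy)-3,5-dimethoxyphenyl]chroman-4-one (CNP0318401.1)
Conditions: H2 (1 atm), 10% Pd/C, EtOAc/MeOH, rt
Reagents that add atoms: none
Why: Palladium-catalysed hydrogenolysis of the three aryl benzyl ethers under neutral conditions, where the ArO–CH2Ph bonds cleave much faster than the secondary benzylic C–OH, the C2–O1 bond or the C4 ketone, the reaction being stopped at full conversion.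

Compound list
1 | 4-bromo-2,6-dimethoxyphenol | COc1cc(Br)cc(OC)c1O | starting material
2 | 2-(4-bromo-2,6-dimethoxyphenoxy)acetic acid | COc1cc(Br)cc(OC)c1OCC(=O)O | intermediate
3 | (R)-4-benzyloxazolidin-2-one | O=C1OC[C@@H](Cc2ccccc2)N1 | starting material
4 | 2-(4-bromo-2,6-dimethoxyphenoxy)acetic pivalic anhydride (not isolated) | COc1cc(Br)cc(OC)c1OCC(=O)OC(=O)C(C)(C)C | intermediate
5 | (R)-4-benzyl-3-[2-(4-bromo-2,6-dimethoxyphenoxy)acetyl]oxazolidin-2-one | COc1cc(Br)cc(OC)c1OCC(=O)N1[C@H](Cc2ccccc2)COC1=O | intermediate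
6 | 4-(benzyloxy)-3-methoxybenzaldehyde | COc1cc(C=O)ccc1OCc1ccccc1 | starting material
7 | (Z)-dibutylboron enolate of 5 (not isolated) | CCCCB(CCCC)O/C(=C\Oc1c(OC)cc(Br)cc1OC)N1[C@H](Cc2ccccc2)COC1=O | intermediate
8 | dibutylboron aldolate of 9 (not isolated) | COc1cc([C@H](OB(CCCC)CCCC)[C@H](C(=O)N2[C@H](Cc3ccccc3)COC2=O)Oc2c(OC)cc(Br)cc2OC)ccc1OCc1ccccc1 | intermediate
9 | (R)-4-benzyl-3-[(2R,3S)-3-[4-(benzyloxy)-3-methoxyphenyl]-2-(4-bromo-2,6-dimethoxyphenoxy)-3-hydroxypropanoyl]oxazolidin-2-one | COc1cc([C@H](O)[C@H](C(=O)N2[C@H](Cc3ccccc3)COC2=O)Oc2c(OC)cc(Br)cc2OC)ccc1OCc1ccccc1 | intermediate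
10 | (1S,2S)-1-[4-(benzyloxy)-3-methoxyphenyl]-2-(4-bromo-2,6-dimethoxyphenoxy)propane-1,3-diol | COc1cc([C@H](O)[C@H](CO)Oc2c(OC)cc(Br)cc2OC)ccc1OCc1ccccc1 | intermediate
11 | (1S,2S)-1-[4-(benzyloxy)-3-methoxyphenyl]-2-(4-bromo-2,6-dimethoxyphenoxy)-3-[(tert-butyldimethylsilyl)oxy]propan-1-ol | COc1cc([C@H](O)[C@H](CO[Si](C)(C)C(C)(C)C)Oc2c(OC)cc(Br)cc2OC)ccc1OCc1ccccc1 | intermediate
12 | (1R,2S)-1-[4-(benzyloxy)-3-methoxyphenyl]-2-(4-bromo-2,6-dimethoxyphenoxy)-3-[(tert-butyldimethylsilyl)oxy]propyl 4-nitrobenzoate | COc1cc([C@@H](OC(=O)c2ccc(cc2)[N+](=O)[O-])[C@H](CO[Si](C)(C)C(C)(C)C)Oc2c(OC)cc(Br)cc2OC)ccc1OCc1ccccc1 | intermediate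
13 | (1R,2S)-1-[4-(benzyloxy)-3-methoxyphenyl]-2-(4-bromo-2,6-dimethoxyphenoxy)-3-[(tert-butyldimethylsilyl)oxy]propan-1-ol | COc1cc([C@@H](O)[C@H](CO[Si](C)(C)C(C)(C)C)Oc2c(OC)cc(Br)cc2OC)ccc1OCc1ccccc1 | intermediate
14 | [4-({(1R,2S)-1-[4-(benzyloxy)-3-methoxyphenyl]-3-[(tert-butyldimethylsilyl)oxy]-1-hydroxypropan-2-yl}oxy)-3,5-dimethoxyphenyl]boronic acid | COc1cc([C@@H](O)[C@H](CO[Si](C)(C)C(C)(C)C)Oc2c(OC)cc(B(O)O)cc2OC)ccc1OCc1ccccc1 | intermediate
15 | 5,7-dihydroxy-4H-chromen-4-one | O=c1ccoc2cc(O)cc(O)c12 | starting material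
16 | 5,7-bis(benzyloxy)-4H-chromen-4-one | O=c1ccoc2cc(OCc3ccccc3)cc(OCc3ccccc3)c12 | intermediate
17 | (2S)-5,7-bis(benzyloxy)-2-[4-({(1R,2S)-1-[4-(benzyloxy)-3-methoxyphenyl]-3-[(tert-butyldimethylsilyl)oxy]-1-hydroxypropan-2-yl}oxy)-3,5-dimethoxyphenyl]chroman-4-one | COc1cc([C@@H](O)[C@H](CO[Si](C)(C)C(C)(C)C)Oc2c(OC)cc([C@@H]3CC(=O)c4c(OCc5ccccc5)cc(OCc5ccccc5)cc4O3)cc2OC)ccc1OCc1ccccc1 | intermediate
18 | (2S)-5,7-bis(benzyloxy)-2-[4-({(1R,2S)-1-[4-(benzyloxy)-3-methoxyphenyl]-1,3-dihydroxypropan-2-yl}oxy)-3,5-dimethoxyphenyl]chroman-4-one | COc1cc([C@@H](O)[C@H](CO)Oc2c(OC)cc([C@@H]3CC(=O)c4c(OCc5ccccc5)cc(OCc5ccccc5)cc4O3)cc2OC)ccc1OCc1ccccc1 | intermediate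
19 | (2S)-5,7-dihydroxy-2-[4-({(1R,2S)-1,3-dihydroxy-1-(4-hydroxy-3-methoxyphenyl)propan-2-yl}oxy)-3,5-dimethoxyphenyl]chroman-4-one | COc1cc([C@@H](O)[C@H](CO)Oc2c(OC)cc([C@@H]3CC(=O)c4c(O)cc(O)cc4O3)cc2OC)ccc1O | target

Total step count: 12. Longest linear sequence: 11 steps (steps 1–8 and 10–12, from compound 1); step 9 is a one-step branch.

Steps most likely to fail

1. Step 10. Carborhodation of the electron-rich 5,7-dialkoxychromone may be slower than protodeboronation of 14, and β-aryloxide elimination of the rhodium enolate followed by re-closure may erode the configuration at C2. The fallback sets out from 13 and comes back at 17. Bromine–lithium exchange on 13 (n-BuLi, 2.2 equiv, THF, −78 °C, the first equivalent forming the alkoxide) and a DMF quench should give 4-({(1R,2S)-1-[4-(benzyloxy)-3-methoxyphenyl]-3-[(tert-butyldimethylsilyl)oxy]-1-hydroxypropan-2-yl}oxy)-3,5-dimethoxybenzaldehyde F1. Claisen–Schmidt condensation of F1 with commercial 1-[2,4-bis(benzyloxy)-6-hydroxyphenyl]ethan-1-one (KOH, EtOH, rt) should give the (E)-2′-hydroxychalcone F2. Intramolecular oxa-Michael addition (6-endo-trig) with a quinine- or quinidine-derived bifunctional thiourea catalyst (pseudoenantiomer chosen for 2S; toluene, rt) then closes ring C to 17; because the side chain is already a single enantiomer, the (2R) epimer is a diastereomer and is removed by preparative HPLC.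

2. Step 6. The alkoxyphosphonium ion may ionise at the electron-rich benzylic carbon, with loss of stereospecificity, or undergo E2 elimination to the enol ether. The fallback sets out from 11 and comes back at 13. Dess–Martin oxidation of 11 (NaHCO3, CH2Cl2, 0 °C) should give the α-aryloxy ketone (2S)-1-[4-(benzyloxy)-3-methoxyphenyl]-2-(4-bromo-2,6-dimethoxyphenoxy)-3-[(tert-butyldimethylsilyl)oxy]propan-1-one F3. Chelation-controlled reduction with Zn(BH4)2 (Et2O, −30 °C), in which zinc bridges the ketone and aryloxy oxygens (Cram chelate) and hydride adds anti to the CH2OTBS group, should give the erythro alcohol 13 directly.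

3. Step 8. Protodehalogenation and protodeboronation of the electron-rich arene may compete, and material may be lost in isolating a polar boronic acid that equilibrates with its boroxine. The fallback sets out from 13 and comes back at 14. Miyaura borylation with bis(pinacolato)diboron (PdCl2(dppf), KOAc, dioxane, 80 °C) should give the chromatographable pinacol boronate F4, and oxidative cleavage of the pinacol ester (NaIO4, NH4OAc, acetone/H2O, rt) should then give 14.

Further compounds
F1 | step 10 | 4-({(1R,2S)-1-[4-(benzyloxy)-3-methoxyphenyl]-3-[(tert-butyldimethylsilyl)oxy]-1-hydroxypropan-2-yl}oxy)-3,5-dimethoxybenzaldehyde | COc1cc([C@@H](O)[C@H](CO[Si](C)(C)C(C)(C)C)Oc2c(OC)cc(C=O)cc2OC)ccc1OCc1ccccc1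
F2 | step 10 | (E)-1-[2,4-bis(benzyloxy)-6-hydroxyphenyl]-3-[4-({(1R,2S)-1-[4-(benzyloxy)-3-methoxyphenyl]-3-[(tert-butyldimethylsilyl)oxy]-1-hydroxypropan-2-yl}oxy)-3,5-dimethoxyphenyl]prop-2-en-1-one | COc1cc([C@@H](O)[C@H](CO[Si](C)(C)C(C)(C)C)Oc2c(OC)cc(/C=C/C(=O)c3c(O)cc(OCc4ccccc4)cc3OCc3ccccc3)cc2OC)ccc1OCc1ccccc1
F3 | step 6 | (2S)-1-[4-(benzyloxy)-3-methoxyphenyl]-2-(4-bromo-2,6-dimethoxyphenoxy)-3-[(tert-butyldimethylsilyl)oxy]propan-1-one | COc1cc(C(=O)[C@H](CO[Si](C)(C)C(C)(C)C)Oc2c(OC)cc(Br)cc2OC)ccc1OCc1ccccc1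
F4 | step 8 | (1R,2S)-1-[4-(benzyloxy)-3-methoxyphenyl]-3-[(tert-butyldimethylsilyl)oxy]-2-[2,6-dimethoxy-4-(4,4,5,5-tetramethyl-1,3,2-dioxaborolan-2-yl)phenoxy]propan-1-ol | COc1cc([C@@H](O)[C@H](CO[Si](C)(C)C(C)(C)C)Oc2c(OC)cc(B3OC(C)(C)C(C)(C)O3)cc2OC)ccc1OCc1ccccc1
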